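**Analysis of the target**

CNP0304855.1 is a C50 carotenoid on the ε,ε-carotene skeleton: an all-E nonaene chain (C7 to C7', methyl branches at C9, C13, C13' and C9') joins two 1,1,5-trimethylcyclohex-4-ene end groups through C6 and C6'. Ring A carries a 3-methylbut-2-enyl group at C2, ring B an (E)-4-hydroxy-3-methylbut-2-enyl group at C2'. The four stereocentres are (2S,6R,2'R,6'S). C2 and C2' have the same sense in space (the descriptors differ only because the hydroxyl raises the rank of the ring B side chain), whereas C6 and C6' are opposite, so ring A is 2,6-cis and ring B 2',6'-trans. In each ring the two stereocentres flank the quaternary C1, so they are 1,3-related across a gem-dimethyl group and every bond made at C2 or C6 is a neopentyl-type bond. Sensitive points are the polyene (light, oxygen, acid), the primary allylic alcohol, and the C6–H and C6'–H bonds, which are allylic to the ring alkene and to the chain and allow epimerisation or migration of the ring alkene into conjugation. Because the halves differ in side chain and in relative configuration, no symmetrical double coupling is possible and each end group has to be made as one stereoisomer. The plan rests on C2 and C2' being the same tertiary stereocentre, with a five-carbon chain beside C1: read C4 as a carbonyl carbon and C2 becomes the β-carbon of a cross-conjugated dienone, so that one enone, 6, serves both rings.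

**Retrosynthetic reasoning**

Target 43 to silyl ether 42. The last operation removes a silyl group from the C4'' oxygen. The ether is carried because a free primary allylic hydroxyl would react along with the C11' hydroxyl when the ring B phosphonium salt is made.

42 to aldehyde 41 and phosphonium salt 22; 41 to phosphonium salt 39 and dialdehyde 40. The chain is cut at C11=C12 and at C11'=C12', the two disubstituted double bonds that flank the central ten-carbon unit. Both cuts together release the symmetrical, purchasable 40 with C13 to C13' in place, and leave two C20 end pieces of the same kind. The two Wittig reactions must be run in sequence because the halves differ; each forms a disubstituted alkene whose Z isomer is strained and reverts on heating.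

22 to dienol 20, dienoate 19, then sulfone 16 and bromo ester 17 (ring B: 39 to 36, 35, then 33 and 17). The dienoates are cut at C7–C8, with C7 as a sulfonyl-stabilised carbanion and C8 as the allylic bromide carbon of 17; loss of the sulfonyl group then creates C7=C8. The cut is not made at C7=C8 by olefination of a C7 aldehyde, because C6 would then stand α to a carbonyl group, where it epimerises and the ring alkene moves into conjugation. The gain is C8 to C11 with the C9 methyl from a commercial reagent. In the forward direction alkylation has to outrun proton transfer, and elimination has to go towards C8, which the ester of 17 ensures.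

16 to aldehyde 14 and phosphonium salt 15; 14 to alcohol 13 and vinyl sulfone 10 (ring B: 33 to 31, 30, then aldehyde 28 and ylide 29; 28 to 27 and 25). The side chains are cut at C2''=C3''. The vinyl group of 10 and 25 already holds C1'' and C2''; its terminal carbon is raised to the aldehyde, and the two rings then diverge through the choice of ylide. The sulfone is inert to all of these reagents, so the side chains are built at this stage.

10 to ester 9, and 25 to ester 24; both to alcohol 7 and acid 8. The C6–C7 bond is traced back to the C4–O bond of an allylic ester through a [3,3] shift followed by decarboxylation. C6 lies between the quaternary C1 and the methyl-bearing C5, so an intramolecular, suprafacial transfer is preferred to any intermolecular attack. The shift turns the C4 configuration into the C6 configuration and delivers C7 directly as a sulfone. The rings differ only in how 8 is attached to 7: with retention for the cis ring (9), with inversion for the trans ring (24).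

7 to enone 6. The carbinol comes from the ketone; the reduction is under substrate control from the vinyl-bearing carbon.

6 to dienone 4 and vinylboronate 5. The bond from C2 to C1'' is cut; in the forward direction a vinyl group is added 1,4 to one arm of a flat, achiral dienone under catalyst control. This is the only step in which absolute configuration is created, and it is placed early so that both end groups draw on the same enantiomer. The methyl group of 4 decides which arm reacts and later becomes the C5 methyl.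

4 to ketone 3, then to 1 and 2. The dienone is reached by α'-methylation of a commercial enone and dehydrogenation; the quaternary carbon allows only one enolate and only one new double bond.

**Alternatives that were turned down**

Alternative 1: The cut is the C1''–C2'' bond of the ring B side chain. A ring B acetic acid, activated as its N-hydroxyphthalimide ester A2, would be joined to the alkenyl iodide A3 by a decarboxylative, nickel-catalysed coupling at a cathode to give A1.
- For it: the side chain arrives in one C(sp3)–C(sp2) step, with the alkene geometry fixed in A3 and the C4'' oxygen already protected. On this bond it is shorter than steps 16 to 19 of the chosen route, which need an oxidation, a Wittig reaction, a reduction and a silylation.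
- Against it: it solves one side chain of one ring only. A2 presupposes that C2', C6' and C7' are already in place, which demands two orthogonal protecting groups, an oxidation of the two-carbon arm to the acid and its activation. Ring A would still need its own coupling or a Wittig reaction, and an electrolysis cell has to be scaled.
- Comparison: the chosen strategy spends its risk on C2, which this alternative does not address, and then makes both side chains from one vinyl group by ordinary two-electron chemistry. Once the acid and its activation are counted, the coupling saves little.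

Alternative 2: The cut is C6–C7 of ring A. A dienylcopper reagent from the dienyl iodide A6 (halogen–lithium exchange, then transmetallation) would attack C6 of the picolinate A5 anti to the leaving group, giving A4 with the alkene moved to C4=C5.
- For it: it is the most convergent way to the C20 unit. C7 to C11 arrive in one step with both alkene geometries set in A6, and no dienolate is passed. On chain geometry and on step count it is stronger than the chosen route, which needs steps 5, 6, 10 and 11 for the same result.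
- Against it: C6 lies between the quaternary C1 and the methyl-bearing C5, the least favourable place for an intermolecular organocopper attack, so direct substitution at C4 and reduction are expected to compete. The cis ring needs the 2,4-trans picolinate, hence an inversion of the reduction product. The dienyl metal is made with tert-butyllithium and may lose geometry.
- Comparison: the chosen route forms the same bond inside a six-membered transition state, where hindrance at C6 matters less, and uses the reduction product 7 unchanged for the cis ring. It pays for this with extra steps.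

Alternative 3: The cut is C6'–C7' of ring B. The stannylmethyl ether A8 of the 2',4'-trans alcohol would undergo tin–lithium exchange, and the α-alkoxy carbanion would shift [2,3] to give the C7' carbinol A7.
- For it: it is suprafacial and intramolecular like the chosen relay, takes two steps from the alcohol, and needs no activated acid. In length it equals steps 13 and 14.
- Against it: it requires etherification of a hindered secondary allylic alkoxide, a [1,2] shift can compete, and tin is used stoichiometrically. Above all, A7 is at the alcohol level: extending the chain means either an aldehyde with the C6' stereocentre α to the carbonyl group, or two further steps to a sulfone.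
- Comparison: the sulfonylacetate rearrangement delivers C7 directly as the sulfone that the C7–C8 bond formation uses, without tin. The [2,3] shift is kept only as a reserve.

Key step: step 3

Remark: positions are given in carotenoid numbering (C1 to C6 ring A, C7 to C15 chain, primes for the ring B half, C1'' to C4'' for the five-carbon side chains); 40 is taken as a purchasable building block.
Remark: the reduction in step 4 is taken to place the hydroxyl cis to the vinyl group, as 5-substituted cyclohex-2-enones generally do; should it favour the other epimer, steps 5 and 13 exchange their roles.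
Remark: (R)-BINAP is assigned in step 3 by analogy with the accepted facial sense for cyclohex-2-enone; if the gem-dimethyl group reversed that sense, the antipodal ligand would be used.

Step 1
Reactants: 1 4,4-dimethylcyclohex-2-en-1-one; 2 iodomethane
Product: 3 rac-4,4,6-trimethylcyclohex-2-en-1-one
Conditions: LiN(i-Pr)2, THF, −78 °C; then 2, −78 → 0 °C
Reagents that add atoms: iodomethane 2, CI
Why: Enolate alkylation; deprotonation can occur only at C6 because C4 is quaternary, and the lithium enolate is C-methylated. The new stereocentre is racemic and is erased in step 2.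

Step 2
Reactants: 3 rac-4,4,6-trimethylcyclohex-2-en-1-one
Product: 4 2,4,4-trimethylcyclohexa-2,5-dien-1-one
Conditions: IBX, DMSO/toluene, 75 °C
Reagents that add atoms: none
Why: IBX dehydrogenation of a ketone through its enol; only the C5–C6 bond can be desaturated, which gives the cross-conjugated dienone. Acid is excluded because 4,4-dialkylcyclohexadienones undergo the dienone–phenol rearrangement.

Step 3
Reactants: 4 2,4,4-trimethylcyclohexa-2,5-dien-1-one; 5 2-ethenyl-4,4,5,5-tetramethyl-1,3,2-dioxaborolane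
Product: 6 (5R)-5-ethenyl-2,4,4-trimethylcyclohex-2-en-1-one
Conditions: Rh(acac)(C2H4)2 (3 mol %), (R)-BINAP (3.3 mol %), KOH (0.5 equiv), 5 (2.5 equiv), 1,4-dioxane/H2O 10:1, 60 → 90 °C
Reagents that add atoms: 2-ethenyl-4,4,5,5-tetramethyl-1,3,2-dioxaborolane 5, C=CB1OC(C)(C)C(C)(C)O1
Why: This is a rhodium-catalysed asymmetric 1,4-addition of an alkenylboron reagent (Hayashi–Miyaura reaction). The boronate is hydrolysed and transmetallated to a hydroxo–BINAP complex of monovalent rhodium; the vinyl–rhodium species inserts the unsubstituted C5=C6 bond of 4, and water protonates the oxa-π-allyl rhodium intermediate, releasing 6 and regenerating the hydroxo complex. The closest known cases are alkenylboron additions to cyclohex-2-enones and desymmetrising additions to 4,4-disubstituted cyclohexa-2,5-dienones. No ring is closed; one C–C bond (C2 to C1'') and one stereocentre are formed. The stereocentre is set by the ligand alone, since the dienone is flat and its two faces at C5 are enantiotopic; (R)-BINAP is chosen because (S)-BINAP is known to deliver to the face of cyclohex-2-enone that corresponds here to the 5S product. The step needs selectivity between the two enone arms, and the C2 methyl group supplies it, because α-substituted enones insert into the rhodium–carbon bond far more slowly. For the same reason the product, an α-methyl enone, should not take up a second vinyl group. Attack beside the quaternary carbon is the slow point, which is why the flat, more electrophilic dienone and an excess of 5 are used.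

Step 4
Reactants: 6 (5R)-5-ethenyl-2,4,4-trimethylcyclohex-2-en-1-one
Product: 7 (1R,5R)-5-ethenyl-2,4,4-trimethylcyclohex-2-en-1-ol
Conditions: NaBH4, CeCl3·7H2O, MeOH, −78 → −20 °C
Reagents that add atoms: none
Why: Luche 1,2-reduction; hydride adds axially to the half-chair that holds the vinyl group equatorial, on the face away from the axial C4 methyl group. The hydroxyl therefore ends pseudo-equatorial and cis to the vinyl group (1R).

Step 5
Reactants: 7 (1R,5R)-5-ethenyl-2,4,4-trimethylcyclohex-2-en-1-ol; 8 2-[(4-methylphenyl)sulfonyl]acetic acid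
Product: 9 (1R,5R)-5-ethenyl-2,4,4-trimethylcyclohex-2-en-1-yl 2-[(4-methylphenyl)sulfonyl]acetate
Conditions: N,N'-dicyclohexylcarbodiimide, 4-(dimethylamino)pyridine (cat.), CH2Cl2, 0 °C → rt
Reagents that add atoms: 2-[(4-methylphenyl)sulfonyl]acetic acid 8, Cc1ccc(cc1)S(=O)(=O)CC(=O)O
Why: Steglich esterification with retention at the carbinol carbon; the acid brings in the sulfonyl group and the carbon that becomes C7.

Step 6
Reactants: 9 (1R,5R)-5-ethenyl-2,4,4-trimethylcyclohex-2-en-1-yl 2-[(4-methylphenyl)sulfonyl]acetate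
Product: 10 1-{[(1R,5R)-5-ethenyl-2,6,6-trimethylcyclohex-2-en-1-yl]methanesulfonyl}-4-methylbenzene
Conditions: N,O-bis(trimethylsilyl)acetamide (0.3 equiv), CH3CO2K (0.1 equiv), toluene, 110 °C
Reagents that add atoms: none
Why: Decarboxylative Claisen rearrangement of an allylic sulfonylacetate (Ireland–Claisen-type [3,3] shift of the silyl ketene acetal, then desilylation and loss of CO2 from the α-sulfonyl carboxylate). The six-membered transition state spans one face of the ring, so the new C6–C7 bond forms on the face that carried oxygen, cis to the vinyl group, while the alkene moves to C4=C5.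

Step 7
Reactants: 10 1-{[(1R,5R)-5-ethenyl-2,6,6-trimethylcyclohex-2-en-1-yl]methanesulfonyl}-4-methylbenzene; 11 hydrogen peroxide
Product: 13 2-[(1R,5R)-4,6,6-trimethyl-5-{[(4-methylphenyl)sulfonyl]methyl}cyclohex-3-en-1-yl]ethan-1-ol, via organoborane 12 (not isolated)
Conditions: 9-BBN, THF, 0 °C → rt; then 11, NaOH, H2O, 0 °C
Reagents that add atoms: hydrogen peroxide 11, OO
Why: Hydroboration–oxidation; 9-BBN adds only to the monosubstituted alkene, boron at the terminal carbon, and leaves the trisubstituted ring alkene and the sulfone untouched. Oxidation with retention gives the primary alcohol.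

Step 8
Reactants: 13 2-[(1R,5R)-4,6,6-trimethyl-5-{[(4-methylphenyl)sulfonyl]methyl}cyclohex-3-en-1-yl]ethan-1-ol
Product: 14 2-[(1R,5R)-4,6,6-trimethyl-5-{[(4-methylphenyl)sulfonyl]methyl}cyclohex-3-en-1-yl]acetaldehyde
Conditions: Dess–Martin periodinane, NaHCO3, CH2Cl2, 0 °C → rt
Reagents that add atoms: none
Why: Dess–Martin oxidation of a primary alcohol under buffered, non-basic conditions; the aldehyde has no stereocentre at its α-carbon.

Step 9
Reactants: 14 2-[(1R,5R)-4,6,6-trimethyl-5-{[(4-methylphenyl)sulfonyl]methyl}cyclohex-3-en-1-yl]acetaldehyde; 15 triphenyl(propan-2-yl)phosphanium iodide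
Product: 16 1-methyl-4-{[(1R,5S)-2,6,6-trimethyl-5-(3-methylbut-2-en-1-yl)cyclohex-2-en-1-yl]methanesulfonyl}benzene
Conditions: 15, NaN(SiMe3)2, THF, 0 °C; then 14, −78 °C → rt
Reagents that add atoms: triphenyl(propan-2-yl)phosphanium iodide 15, CC(C)[P+](c1ccccc1)(c1ccccc1)c1ccccc1.[I-]
Why: Wittig olefination with the non-stabilised isopropylidene ylide; the new alkene carries two identical methyl groups, so no geometry arises. The ylide is too weak a base to deprotonate the sulfone.

Step 10
Reactants: 16 1-methyl-4-{[(1R,5S)-2,6,6-trimethyl-5-(3-methylbut-2-en-1-yl)cyclohex-2-en-1-yl]methanesulfonyl}benzene; 17 ethyl (2E)-4-bromo-3-methylbut-2-enoate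
Product: 19 ethyl (2E,4E)-3-methyl-5-[(1R,5S)-2,6,6-trimethyl-5-(3-methylbut-2-en-1-yl)cyclohex-2-en-1-yl]penta-2,4-dienoate, via alkylated sulfone 18 (not isolated)
Conditions: n-BuLi, THF, −78 °C; 17, −78 °C; then NaOC2H5, EtOH, −78 °C → rt
Reagents that add atoms: ethyl (2E)-4-bromo-3-methylbut-2-enoate 17, CCOC(=O)/C=C(\C)CBr
Why: Julia-type sulfone alkylation followed by dehydrosulfonylation; the α-sulfonyl carbanion displaces the allylic bromide (C7–C8 bond), then ethoxide removes the C8 proton, which the ester activates vinylogously, and sulfinate leaves from C7 (E1cB) to give the trans C7=C8 bond in conjugation. C6 never becomes part of a carbanion or carbonyl system and keeps its configuration; E geometry at C9=C10 is the preferred outcome when the dienolate collapses.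

Step 11
Reactants: 19 ethyl (2E,4E)-3-methyl-5-[(1R,5S)-2,6,6-trimethyl-5-(3-methylbut-2-en-1-yl)cyclohex-2-en-1-yl]penta-2,4-dienoate
Product: 20 (2E,4E)-3-methyl-5-[(1R,5S)-2,6,6-trimethyl-5-(3-methylbut-2-en-1-yl)cyclohex-2-en-1-yl]penta-2,4-dien-1-ol
Conditions: i-Bu2AlH, CH2Cl2, −78 °C; KNaC4H4O6 aq.
Reagents that add atoms: none
Why: 1,2-Reduction of a conjugated ester to the allylic alcohol by an aluminium hydride; no other reducible group is present.

Step 12
Reactants: 20 (2E,4E)-3-methyl-5-[(1R,5S)-2,6,6-trimethyl-5-(3-methylbut-2-en-1-yl)cyclohex-2-en-1-yl]penta-2,4-dien-1-ol; 21 triphenylphosphane hydrobromide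
Product: 22 [(2E,4E)-3-methyl-5-[(1R,5S)-2,6,6-trimethyl-5-(3-methylbut-2-en-1-yl)cyclohex-2-en-1-yl]penta-2,4-dien-1-yl]triphenylphosphanium bromide
Conditions: 21, MeOH, rt, dark, argon
Reagents that add atoms: triphenylphosphane hydrobromide 21, [PH+](c1ccccc1)(c1ccccc1)c1ccccc1.[Br-]
Why: Phosphonium salt formation from an allylic alcohol; ionisation gives a pentadienyl cation that the phosphane captures at the unhindered terminus C11, so the conjugated diene is kept.

Step 13
Reactants: 7 (1R,5R)-5-ethenyl-2,4,4-trimethylcyclohex-2-en-1-ol; 8 2-[(4-methylphenyl)sulfonyl]acetic acid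
Product: 24 (1S,5R)-5-ethenyl-2,4,4-trimethylcyclohex-2-en-1-yl 2-[(4-methylphenyl)sulfonyl]acetate
Conditions: triphenylphosphane 23, diisopropyl azodicarboxylate, THF, 0 °C → rt
Reagents that add atoms: 2-[(4-methylphenyl)sulfonyl]acetic acid 8, Cc1ccc(cc1)S(=O)(=O)CC(=O)O
Why: Mitsunobu esterification; the carboxylate displaces the alkoxyphosphonium ion of 7 with inversion at C1, which puts the ester trans to the vinyl group. The acid is about as strong as chloroacetic acid, the usual choice for inverting hindered secondary alcohols.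

Step 14
Reactants: 24 (1S,5R)-5-ethenyl-2,4,4-trimethylcyclohex-2-en-1-yl 2-[(4-methylphenyl)sulfonyl]acetate
Product: 25 1-{[(1S,5R)-5-ethenyl-2,6,6-trimethylcyclohex-2-en-1-yl]methanesulfonyl}-4-methylbenzene
Conditions: N,O-bis(trimethylsilyl)acetamide (0.3 equiv), CH3CO2K (0.1 equiv), toluene, 110 °C
Reagents that add atoms: none
Why: The same decarboxylative Claisen rearrangement as in step 6; the suprafacial shift now runs on the face opposite to the vinyl group and gives the 2',6'-trans ring.

Step 15
Reactants: 25 1-{[(1S,5R)-5-ethenyl-2,6,6-trimethylcyclohex-2-en-1-yl]methanesulfonyl}-4-methylbenzene; 11 hydrogen peroxide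
Product: 27 2-[(1R,5S)-4,6,6-trimethyl-5-{[(4-methylphenyl)sulfonyl]methyl}cyclohex-3-en-1-yl]ethan-1-ol, via organoborane 26 (not isolated)
Conditions: 9-BBN, THF, 0 °C → rt; then 11, NaOH, H2O, 0 °C
Reagents that add atoms: hydrogen peroxide 11, OO
Why: Hydroboration–oxidation as in step 7; only the terminal alkene reacts.

Step 16
Reactants: 27 2-[(1R,5S)-4,6,6-trimethyl-5-{[(4-methylphenyl)sulfonyl]methyl}cyclohex-3-en-1-yl]ethan-1-ol
Product: 28 2-[(1R,5S)-4,6,6-trimethyl-5-{[(4-methylphenyl)sulfonyl]methyl}cyclohex-3-en-1-yl]acetaldehyde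
Conditions: Dess–Martin periodinane, NaHCO3, CH2Cl2, 0 °C → rt
Reagents that add atoms: none
Why: Dess–Martin oxidation as in step 8.

Step 17
Reactants: 28 2-[(1R,5S)-4,6,6-trimethyl-5-{[(4-methylphenyl)sulfonyl]methyl}cyclohex-3-en-1-yl]acetaldehyde; 29 ethyl 2-(triphenyl-λ5-phosphanylidene)propanoate
Product: 30 ethyl (2E)-2-methyl-4-[(1R,5S)-4,6,6-trimethyl-5-{[(4-methylphenyl)sulfonyl]methyl}cyclohex-3-en-1-yl]but-2-enoate
Conditions: 29, CH2Cl2, rt → 40 °C
Reagents that add atoms: ethyl 2-(triphenyl-λ5-phosphanylidene)propanoate 29, CCOC(=O)C(C)=P(c1ccccc1)(c1ccccc1)c1ccccc1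
Why: Wittig reaction with a stabilised ylide; reversible oxaphosphetane formation should place the ester trans to the chain, which is the E geometry of the hydroxyprenyl group.

Step 18
Reactants: 30 ethyl (2E)-2-methyl-4-[(1R,5S)-4,6,6-trimethyl-5-{[(4-methylphenyl)sulfonyl]methyl}cyclohex-3-en-1-yl]but-2-enoate
Product: 31 (2E)-2-methyl-4-[(1R,5S)-4,6,6-trimethyl-5-{[(4-methylphenyl)sulfonyl]methyl}cyclohex-3-en-1-yl]but-2-en-1-ol
Conditions: i-Bu2AlH, CH2Cl2, −78 °C; KNaC4H4O6 aq.
Reagents that add atoms: none
Why: 1,2-Reduction of the enoate to the allylic alcohol; the sulfone is inert at this temperature.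

Step 19
Reactants: 31 (2E)-2-methyl-4-[(1R,5S)-4,6,6-trimethyl-5-{[(4-methylphenyl)sulfonyl]methyl}cyclohex-3-en-1-yl]but-2-en-1-ol; 32 tert-butyl(chloro)dimethylsilane
Product: 33 tert-butyldimethyl{[(2E)-2-methyl-4-[(1R,5S)-4,6,6-trimethyl-5-{[(4-methylphenyl)sulfonyl]methyl}cyclohex-3-en-1-yl]but-2-en-1-yl]oxy}silane
Conditions: 32, imidazole, DMF, rt
Reagents that add atoms: tert-butyl(chloro)dimethylsilane 32, CC(C)(C)[Si](C)(C)Cl
Why: Silylation of a primary alcohol; the ether withstands the organolithium, alkoxide and hydride reagents that follow and keeps this hydroxyl out of the phosphonium salt formation.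

Step 20
Reactants: 33 tert-butyldimethyl{[(2E)-2-methyl-4-[(1R,5S)-4,6,6-trimethyl-5-{[(4-methylphenyl)sulfonyl]methyl}cyclohex-3-en-1-yl]but-2-en-1-yl]oxy}silane; 17 ethyl (2E)-4-bromo-3-methylbut-2-enoate
Product: 35 ethyl (2E,4E)-5-[(1S,5R)-5-{(2E)-4-[(tert-butyldimethylsilyl)oxy]-3-methylbut-2-en-1-yl}-2,6,6-trimethylcyclohex-2-en-1-yl]-3-methylpenta-2,4-dienoate, via alkylated sulfone 34 (not isolated)
Conditions: n-BuLi, THF, −78 °C; 17, −78 °C; then NaOC2H5, EtOH, −78 °C → rt
Reagents that add atoms: ethyl (2E)-4-bromo-3-methylbut-2-enoate 17, CCOC(=O)/C=C(\C)CBr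
Why: Julia-type alkylation and dehydrosulfonylation as in step 10; the silyl ether is stable to both bases over the time needed.

Step 21
Reactants: 35 ethyl (2E,4E)-5-[(1S,5R)-5-{(2E)-4-[(tert-butyldimethylsilyl)oxy]-3-methylbut-2-en-1-yl}-2,6,6-trimethylcyclohex-2-en-1-yl]-3-methylpenta-2,4-dienoate
Product: 36 (2E,4E)-5-[(1S,5R)-5-{(2E)-4-[(tert-butyldimethylsilyl)oxy]-3-methylbut-2-en-1-yl}-2,6,6-trimethylcyclohex-2-en-1-yl]-3-methylpenta-2,4-dien-1-ol
Conditions: i-Bu2AlH, CH2Cl2, −78 °C; KNaC4H4O6 aq.
Reagents that add atoms: none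
Why: 1,2-Reduction of the dienoate as in step 11.

Step 22
Reactants: 36 (2E,4E)-5-[(1S,5R)-5-{(2E)-4-[(tert-butyldimethylsilyl)oxy]-3-methylbut-2-en-1-yl}-2,6,6-trimethylcyclohex-2-en-1-yl]-3-methylpenta-2,4-dien-1-ol; 37 tetrabromomethane; 23 triphenylphosphane
Product: 39 [(2E,4E)-5-[(1S,5R)-5-{(2E)-4-[(tert-butyldimethylsilyl)oxy]-3-methylbut-2-en-1-yl}-2,6,6-trimethylcyclohex-2-en-1-yl]-3-methylpenta-2,4-dien-1-yl]triphenylphosphanium bromide, via allylic bromide 38 (not isolated)
Conditions: 37, 23, CH2Cl2, −20 → 0 °C; then further 23, rt, dark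
Reagents that add atoms: tetrabromomethane 37, BrC(Br)(Br)Br; triphenylphosphane 23, c1ccc(cc1)P(c1ccccc1)c1ccccc1
Why: Appel bromination of the allylic alcohol under neutral conditions, then quaternisation of triphenylphosphane by the allylic bromide in the same flask. The acidic reagent of step 12 is avoided here so that the allylic silyl ether is neither cleaved nor ionised.

Step 23
Reactants: 39 [(2E,4E)-5-[(1S,5R)-5-{(2E)-4-[(tert-butyldimethylsilyl)oxy]-3-methylbut-2-en-1-yl}-2,6,6-trimethylcyclohex-2-en-1-yl]-3-methylpenta-2,4-dien-1-yl]triphenylphosphanium bromide; 40 (2E,4E,6E)-2,7-dimethylocta-2,4,6-trienedial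
Product: 41 (2E,4E,6E,8E,10E,12E)-13-[(1S,5R)-5-{(2E)-4-[(tert-butyldimethylsilyl)oxy]-3-methylbut-2-en-1-yl}-2,6,6-trimethylcyclohex-2-en-1-yl]-2,7,11-trimethyltrideca-2,4,6,8,10,12-hexaenal
Conditions: NaOCH3, MeOH/CH2Cl2, 0 °C → rt, 40 in three-fold excess; then EtOAc, reflux, dark
Reagents that add atoms: (2E,4E,6E)-2,7-dimethylocta-2,4,6-trienedial 40, O=C/C(C)=C/C=C/C=C(C)/C=O
Why: Wittig reaction of the allylic ylide with one aldehyde group of the dialdehyde (C11'=C12'); the excess of 40 suppresses double condensation. A Z isomer at the new disubstituted bond is sterically strained and should revert to E on heating.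

Step 24
Reactants: 41 (2E,4E,6E,8E,10E,12E)-13-[(1S,5R)-5-{(2E)-4-[(tert-butyldimethylsilyl)oxy]-3-methylbut-2-en-1-yl}-2,6,6-trimethylcyclohex-2-en-1-yl]-2,7,11-trimethyltrideca-2,4,6,8,10,12-hexaenal; 22 [(2E,4E)-3-methyl-5-[(1R,5S)-2,6,6-trimethyl-5-(3-methylbut-2-en-1-yl)cyclohex-2-en-1-yl]penta-2,4-dien-1-yl]triphenylphosphanium bromide
Product: 42 all-E (2S,6R,2'R,6'S)-2'-{(2E)-4-[(tert-butyldimethylsilyl)oxy]-3-methylbut-2-en-1-yl}-2-(3-methylbut-2-en-1-yl)-ε,ε-carotene
Conditions: 22 (1.3 equiv), NaOCH3, MeOH/CH2Cl2, 0 °C → rt; then EtOAc, reflux, dark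
Reagents that add atoms: none
Why: Second Wittig reaction (C11=C12) joins the ring A half to the apo-aldehyde; thermal equilibration again removes the strained Z isomer at the new bond. The mild alkoxide base does not touch C6–H or C6'–H.

Step 25
Reactants: 42 all-E (2S,6R,2'R,6'S)-2'-{(2E)-4-[(tert-butyldimethylsilyl)oxy]-3-methylbut-2-en-1-yl}-2-(3-methylbut-2-en-1-yl)-ε,ε-carotene
Product: 43 all-E (2S,6R,2'R,6'S)-2'-[(2E)-4-hydroxy-3-methylbut-2-en-1-yl]-2-(3-methylbut-2-en-1-yl)-ε,ε-carotene (CNP0304855.1)
Conditions: Bu4NF, AcOH, THF, 0 °C → rt, dark, argon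
Reagents that add atoms: none
Why: Fluoride-induced cleavage of the silyl ether; buffering with acetic acid keeps the medium close to neutral, so neither the polyene nor the doubly allylic ring positions are affected.

**Compound list**

1 | 4,4-dimethylcyclohex-2-en-1-one | CC1(C)CCC(=O)C=C1 | starting material
2 | iodomethane | CI | starting material
3 | rac-4,4,6-trimethylcyclohex-2-en-1-one | CC1CC(C)(C)C=CC1=O | intermediate
4 | 2,4,4-trimethylcyclohexa-2,5-dien-1-one | CC1=CC(C)(C)C=CC1=O | intermediate
5 | 2-ethenyl-4,4,5,5-tetramethyl-1,3,2-dioxaborolane | C=CB1OC(C)(C)C(C)(C)O1 | starting material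
6 | (5R)-5-ethenyl-2,4,4-trimethylcyclohex-2-en-1-one | C=C[C@H]1CC(=O)C(C)=CC1(C)C | intermediate
7 | (1R,5R)-5-ethenyl-2,4,4-trimethylcyclohex-2-en-1-ol (hydroxyl cis to vinyl) | C=C[C@H]1C[C@@H](O)C(C)=CC1(C)C | intermediate
8 | 2-[(4-methylphenyl)sulfonyl]acetic acid | Cc1ccc(cc1)S(=O)(=O)CC(=O)O | starting material
9 | (1R,5R)-5-ethenyl-2,4,4-trimethylcyclohex-2-en-1-yl 2-[(4-methylphenyl)sulfonyl]acetate | C=C[C@H]1C[C@@H](OC(=O)CS(=O)(=O)c2ccc(C)cc2)C(C)=CC1(C)C | intermediate
10 | 1-{[(1R,5R)-5-ethenyl-2,6,6-trimethylcyclohex-2-en-1-yl]methanesulfonyl}-4-methylbenzene (ring substituents cis) | C=C[C@H]1CC=C(C)[C@@H](CS(=O)(=O)c2ccc(C)cc2)C1(C)C | intermediate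
11 | hydrogen peroxide | OO | starting material
12 | 9-BBN adduct of 10: 9-{2-[4,6,6-trimethyl-5-{[(4-methylphenyl)sulfonyl]methyl}cyclohex-3-en-1-yl]ethyl}-9-borabicyclo[3.3.1]nonane, ring configuration as in 10 | B3(C4CCCC3CCC4)CC[C@H]1CC=C(C)[C@@H](CS(=O)(=O)c2ccc(C)cc2)C1(C)C | intermediate
13 | 2-[(1R,5R)-4,6,6-trimethyl-5-{[(4-methylphenyl)sulfonyl]methyl}cyclohex-3-en-1-yl]ethan-1-ol | OCC[C@H]1CC=C(C)[C@@H](CS(=O)(=O)c2ccc(C)cc2)C1(C)C | intermediate
14 | 2-[(1R,5R)-4,6,6-trimethyl-5-{[(4-methylphenyl)sulfonyl]methyl}cyclohex-3-en-1-yl]acetaldehyde | O=CC[C@H]1CC=C(C)[C@@H](CS(=O)(=O)c2ccc(C)cc2)C1(C)C | intermediate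
15 | triphenyl(propan-2-yl)phosphanium iodide | CC(C)[P+](c1ccccc1)(c1ccccc1)c1ccccc1.[I-] | starting material
16 | 1-methyl-4-{[(1R,5S)-2,6,6-trimethyl-5-(3-methylbut-2-en-1-yl)cyclohex-2-en-1-yl]methanesulfonyl}benzene | CC(C)=CC[C@H]1CC=C(C)[C@@H](CS(=O)(=O)c2ccc(C)cc2)C1(C)C | intermediate
17 | ethyl (2E)-4-bromo-3-methylbut-2-enoate | CCOC(=O)/C=C(\C)CBr | starting material
18 | ethyl (2E)-3-methyl-5-[(4-methylphenyl)sulfonyl]-5-[(1R,5S)-2,6,6-trimethyl-5-(3-methylbut-2-en-1-yl)cyclohex-2-en-1-yl]pent-2-enoate (both epimers at the sulfonyl-bearing carbon) | CC(C)=CC[C@H]1CC=C(C)[C@@H](C(C/C(C)=C/C(=O)OCC)S(=O)(=O)c2ccc(C)cc2)C1(C)C | intermediate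
19 | ethyl (2E,4E)-3-methyl-5-[(1R,5S)-2,6,6-trimethyl-5-(3-methylbut-2-en-1-yl)cyclohex-2-en-1-yl]penta-2,4-dienoate | CC(C)=CC[C@H]1CC=C(C)[C@@H](/C=C/C(C)=C/C(=O)OCC)C1(C)C | intermediate
20 | (2E,4E)-3-methyl-5-[(1R,5S)-2,6,6-trimethyl-5-(3-methylbut-2-en-1-yl)cyclohex-2-en-1-yl]penta-2,4-dien-1-ol | CC(C)=CC[C@H]1CC=C(C)[C@@H](/C=C/C(C)=C/CO)C1(C)C | intermediate
21 | triphenylphosphane hydrobromide (triphenylphosphanium bromide) | [PH+](c1ccccc1)(c1ccccc1)c1ccccc1.[Br-] | starting material
22 | [(2E,4E)-3-methyl-5-[(1R,5S)-2,6,6-trimethyl-5-(3-methylbut-2-en-1-yl)cyclohex-2-en-1-yl]penta-2,4-dien-1-yl]triphenylphosphanium bromide | CC(C)=CC[C@H]1CC=C(C)[C@@H](/C=C/C(C)=C/C[P+](c2ccccc2)(c2ccccc2)c2ccccc2)C1(C)C.[Br-] | intermediate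
23 | triphenylphosphane | c1ccc(cc1)P(c1ccccc1)c1ccccc1 | starting material
24 | (1S,5R)-5-ethenyl-2,4,4-trimethylcyclohex-2-en-1-yl 2-[(4-methylphenyl)sulfonyl]acetate (ester trans to vinyl) | C=C[C@H]1C[C@H](OC(=O)CS(=O)(=O)c2ccc(C)cc2)C(C)=CC1(C)C | intermediate
25 | 1-{[(1S,5R)-5-ethenyl-2,6,6-trimethylcyclohex-2-en-1-yl]methanesulfonyl}-4-methylbenzene (ring substituents trans) | C=C[C@H]1CC=C(C)[C@H](CS(=O)(=O)c2ccc(C)cc2)C1(C)C | intermediate
26 | 9-BBN adduct of 25: 9-{2-[4,6,6-trimethyl-5-{[(4-methylphenyl)sulfonyl]methyl}cyclohex-3-en-1-yl]ethyl}-9-borabicyclo[3.3.1]nonane, ring configuration as in 25 | B3(C4CCCC3CCC4)CC[C@H]1CC=C(C)[C@H](CS(=O)(=O)c2ccc(C)cc2)C1(C)C | intermediate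
27 | 2-[(1R,5S)-4,6,6-trimethyl-5-{[(4-methylphenyl)sulfonyl]methyl}cyclohex-3-en-1-yl]ethan-1-ol | OCC[C@H]1CC=C(C)[C@H](CS(=O)(=O)c2ccc(C)cc2)C1(C)C | intermediate
28 | 2-[(1R,5S)-4,6,6-trimethyl-5-{[(4-methylphenyl)sulfonyl]methyl}cyclohex-3-en-1-yl]acetaldehyde | O=CC[C@H]1CC=C(C)[C@H](CS(=O)(=O)c2ccc(C)cc2)C1(C)C | intermediate
29 | ethyl 2-(triphenyl-λ5-phosphanylidene)propanoate | CCOC(=O)C(C)=P(c1ccccc1)(c1ccccc1)c1ccccc1 | starting material
30 | ethyl (2E)-2-methyl-4-[(1R,5S)-4,6,6-trimethyl-5-{[(4-methylphenyl)sulfonyl]methyl}cyclohex-3-en-1-yl]but-2-enoate | CCOC(=O)/C(C)=C/C[C@H]1CC=C(C)[C@H](CS(=O)(=O)c2ccc(C)cc2)C1(C)C | intermediate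
31 | (2E)-2-methyl-4-[(1R,5S)-4,6,6-trimethyl-5-{[(4-methylphenyl)sulfonyl]methyl}cyclohex-3-en-1-yl]but-2-en-1-ol | OC/C(C)=C/C[C@H]1CC=C(C)[C@H](CS(=O)(=O)c2ccc(C)cc2)C1(C)C | intermediate
32 | tert-butyl(chloro)dimethylsilane | CC(C)(C)[Si](C)(C)Cl | starting material
33 | tert-butyldimethyl{[(2E)-2-methyl-4-[(1R,5S)-4,6,6-trimethyl-5-{[(4-methylphenyl)sulfonyl]methyl}cyclohex-3-en-1-yl]but-2-en-1-yl]oxy}silane | CC(C)(C)[Si](C)(C)OC/C(C)=C/C[C@H]1CC=C(C)[C@H](CS(=O)(=O)c2ccc(C)cc2)C1(C)C | intermediate
34 | ethyl (2E)-5-[(1S,5R)-5-{(2E)-4-[(tert-butyldimethylsilyl)oxy]-3-methylbut-2-en-1-yl}-2,6,6-trimethylcyclohex-2-en-1-yl]-3-methyl-5-[(4-methylphenyl)sulfonyl]pent-2-enoate (both epimers at the sulfonyl-bearing carbon) | CC(C)(C)[Si](C)(C)OC/C(C)=C/C[C@H]1CC=C(C)[C@H](C(C/C(C)=C/C(=O)OCC)S(=O)(=O)c2ccc(C)cc2)C1(C)C | intermediate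
35 | ethyl (2E,4E)-5-[(1S,5R)-5-{(2E)-4-[(tert-butyldimethylsilyl)oxy]-3-methylbut-2-en-1-yl}-2,6,6-trimethylcyclohex-2-en-1-yl]-3-methylpenta-2,4-dienoate | CC(C)(C)[Si](C)(C)OC/C(C)=C/C[C@H]1CC=C(C)[C@H](/C=C/C(C)=C/C(=O)OCC)C1(C)C | intermediate
36 | (2E,4E)-5-[(1S,5R)-5-{(2E)-4-[(tert-butyldimethylsilyl)oxy]-3-methylbut-2-en-1-yl}-2,6,6-trimethylcyclohex-2-en-1-yl]-3-methylpenta-2,4-dien-1-ol | CC(C)(C)[Si](C)(C)OC/C(C)=C/C[C@H]1CC=C(C)[C@H](/C=C/C(C)=C/CO)C1(C)C | intermediate
37 | tetrabromomethane | BrC(Br)(Br)Br | starting material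
38 | (1S,5R)-1-[(1E,3E)-5-bromo-3-methylpenta-1,3-dien-1-yl]-5-{(2E)-4-[(tert-butyldimethylsilyl)oxy]-3-methylbut-2-en-1-yl}-2,6,6-trimethylcyclohex-2-ene | CC(C)(C)[Si](C)(C)OC/C(C)=C/C[C@H]1CC=C(C)[C@H](/C=C/C(C)=C/CBr)C1(C)C | intermediate
39 | [(2E,4E)-5-[(1S,5R)-5-{(2E)-4-[(tert-butyldimethylsilyl)oxy]-3-methylbut-2-en-1-yl}-2,6,6-trimethylcyclohex-2-en-1-yl]-3-methylpenta-2,4-dien-1-yl]triphenylphosphanium bromide | CC(C)(C)[Si](C)(C)OC/C(C)=C/C[C@H]1CC=C(C)[C@H](/C=C/C(C)=C/C[P+](c2ccccc2)(c2ccccc2)c2ccccc2)C1(C)C.[Br-] | intermediate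
40 | (2E,4E,6E)-2,7-dimethylocta-2,4,6-trienedial | O=C/C(C)=C/C=C/C=C(C)/C=O | starting material
41 | (2E,4E,6E,8E,10E,12E)-13-[(1S,5R)-5-{(2E)-4-[(tert-butyldimethylsilyl)oxy]-3-methylbut-2-en-1-yl}-2,6,6-trimethylcyclohex-2-en-1-yl]-2,7,11-trimethyltrideca-2,4,6,8,10,12-hexaenal | O=C/C(C)=C/C=C/C=C(C)/C=C/C=C(C)/C=C/[C@H]1C(C)=CC[C@H](C/C=C(\C)CO[Si](C)(C)C(C)(C)C)C1(C)C | intermediate
42 | all-E (2S,6R,2'R,6'S)-2'-{(2E)-4-[(tert-butyldimethylsilyl)oxy]-3-methylbut-2-en-1-yl}-2-(3-methylbut-2-en-1-yl)-ε,ε-carotene | CC(C)=CC[C@H]1CC=C(C)[C@@H](/C=C/C(C)=C/C=C/C(C)=C/C=C/C=C(C)/C=C/C=C(C)/C=C/[C@H]2C(C)=CC[C@H](C/C=C(\C)CO[Si](C)(C)C(C)(C)C)C2(C)C)C1(C)C | intermediate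
43 | all-E (2S,6R,2'R,6'S)-2'-[(2E)-4-hydroxy-3-methylbut-2-en-1-yl]-2-(3-methylbut-2-en-1-yl)-ε,ε-carotene (CNP0304855.1) | CC(C)=CC[C@H]1CC=C(C)[C@@H](/C=C/C(C)=C/C=C/C(C)=C/C=C/C=C(C)/C=C/C=C(C)/C=C/[C@H]2C(C)=CC[C@H](C/C=C(\C)CO)C2(C)C)C1(C)C | target

**Step count and least certain steps**

Total: 25 steps. Longest linear sequence: 17 steps (steps 1 to 4, 13 to 22, 23 to 25); the ring A branch (steps 5 to 12) joins at step 24.

Step 3 (key step). Insertion at a β-carbon that adjoins a quaternary centre may be slower than protodeboronation of the vinylboron reagent, so conversion may stall. Enantioface discrimination may also fall, because the gem-dimethyl group sits next to the reacting carbon and is absent from the model enones. The fallback gives up asymmetric catalysis for a resolution. Setting out from 4, copper-catalysed 1,4-addition of CH2=CHMgBr (CuBr·SMe2, THF, −78 °C), which tolerates this hindrance and should prefer the same unsubstituted arm, gives racemic 5-ethenyl-2,4,4-trimethylcyclohex-2-en-1-one F1. Luche reduction as in step 4 gives the racemic cis alcohol rac-(1R,5R)-5-ethenyl-2,4,4-trimethylcyclohex-2-en-1-ol F2. Acylation with vinyl acetate, catalysed by the lipase of Burkholderia cepacia, should by the empirical rule for secondary alcohols convert the 1R enantiomer into (1R,5R)-5-ethenyl-2,4,4-trimethylcyclohex-2-en-1-yl acetate F3 and leave (1S,5S)-5-ethenyl-2,4,4-trimethylcyclohex-2-en-1-ol F4. After separation, methanolysis of F3 (K2CO3, MeOH) comes back to the route at 7.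

Step 6. The [3,3] shift has to form a bond at C6, between the gem-dimethyl carbon and the methyl-bearing alkene carbon, and in this series on the face that carries the vinyl group. If the shift is slow, desilylation back to 9 or thermal loss of the sulfonylacetic acid to a diene can take over. Step 14 is the same reaction on the less hindered face and is judged less exposed. The fallback replaces the [3,3] shift by a [2,3] shift and builds the sulfone afterwards. Setting out from 7, O-alkylation with (iodomethyl)tributylstannane (KH, THF) gives tributyl({[(1R,5R)-5-ethenyl-2,4,4-trimethylcyclohex-2-en-1-yl]oxy}methyl)stannane F5. Tin–lithium exchange (n-BuLi, THF, −78 °C) and Still–Wittig rearrangement give [(1R,5R)-5-ethenyl-2,6,6-trimethylcyclohex-2-en-1-yl]methanol F6. Bis(4-methylphenyl) disulfide and PBu3 convert this into 1-({[(1R,5R)-5-ethenyl-2,6,6-trimethylcyclohex-2-en-1-yl]methyl}sulfanyl)-4-methylbenzene F7. Oxidation at sulfur ((NH4)6Mo7O24, H2O2, EtOH) comes back to the route at 10.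

Step 13. The ester formed still has an acidic methylene group and may itself be alkylated by a second alkoxyphosphonium ion. The allylic alkoxyphosphonium ion may also lose a proton to give a diene instead of being displaced. The fallback sets the carbinol configuration by reagent-controlled reduction and does not invert. Setting out from 6, Corey–Bakshi–Shibata reduction ((R)-2-methyl-CBS-oxazaborolidine, catecholborane, toluene, −78 °C), with the alkenyl arm acting as the larger ketone substituent, should give (1S,5R)-5-ethenyl-2,4,4-trimethylcyclohex-2-en-1-ol F8. Esterification with 8 as in step 5 comes back to the route at 24.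

Step 10 (step 20 is the same reaction). Double-bond geometry at C9=C10 may be lost while the dienolate exists, and proton transfer from the acidic γ-position of 17 to the sulfonyl carbanion may replace substitution. The fallback makes the C7=C8 bond by carbonyl addition and reductive elimination, so the C9=C10 bond is never part of an enolate. Setting out from 16, the lithiated sulfone (n-BuLi, THF, −78 °C) is added to (2E)-4-[(tert-butyldimethylsilyl)oxy]-2-methylbut-2-enal F9. The alkoxide is trapped with benzoyl chloride to give (3E)-5-[(tert-butyldimethylsilyl)oxy]-3-methyl-1-[(4-methylphenyl)sulfonyl]-1-[(1R,5S)-2,6,6-trimethyl-5-(3-methylbut-2-en-1-yl)cyclohex-2-en-1-yl]pent-3-en-2-yl benzoate F10. Reductive elimination (Na(Hg), Na2HPO4, MeOH/THF, −20 °C; Julia–Lythgoe olefination) gives tert-butyldimethyl{[(2E,4E)-3-methyl-5-[(1R,5S)-2,6,6-trimethyl-5-(3-methylbut-2-en-1-yl)cyclohex-2-en-1-yl]penta-2,4-dien-1-yl]oxy}silane F11, the same compound as A4. Bu4NF in THF comes back to the route at 20.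

**Further compounds**

F1 | step 3 | rac-5-ethenyl-2,4,4-trimethylcyclohex-2-en-1-one | C=CC1CC(=O)C(C)=CC1(C)C
F2 | step 3 | rac-(1R,5R)-5-ethenyl-2,4,4-trimethylcyclohex-2-en-1-ol (both enantiomers of the cis alcohol) | C=C[C@H]1C[C@@H](O)C(C)=CC1(C)C.C=C[C@@H]1C[C@H](O)C(C)=CC1(C)C
F3 | step 3 | (1R,5R)-5-ethenyl-2,4,4-trimethylcyclohex-2-en-1-yl acetate | C=C[C@H]1C[C@@H](OC(C)=O)C(C)=CC1(C)C
F4 | step 3 | (1S,5S)-5-ethenyl-2,4,4-trimethylcyclohex-2-en-1-ol | C=C[C@@H]1C[C@H](O)C(C)=CC1(C)C
F5 | step 6 | tributyl({[(1R,5R)-5-ethenyl-2,4,4-trimethylcyclohex-2-en-1-yl]oxy}methyl)stannane | C=C[C@H]1C[C@@H](OC[Sn](CCCC)(CCCC)CCCC)C(C)=CC1(C)C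
F6 | step 6 | [(1R,5R)-5-ethenyl-2,6,6-trimethylcyclohex-2-en-1-yl]methanol | C=C[C@H]1CC=C(C)[C@@H](CO)C1(C)C
F7 | step 6 | 1-({[(1R,5R)-5-ethenyl-2,6,6-trimethylcyclohex-2-en-1-yl]methyl}sulfanyl)-4-methylbenzene | C=C[C@H]1CC=C(C)[C@@H](CSc2ccc(C)cc2)C1(C)C
F8 | step 13 | (1S,5R)-5-ethenyl-2,4,4-trimethylcyclohex-2-en-1-ol | C=C[C@H]1C[C@H](O)C(C)=CC1(C)C
F9 | step 10 | (2E)-4-[(tert-butyldimethylsilyl)oxy]-2-methylbut-2-enal | O=C/C(C)=C/CO[Si](C)(C)C(C)(C)C
F10 | step 10 | (3E)-5-[(tert-butyldimethylsilyl)oxy]-3-methyl-1-[(4-methylphenyl)sulfonyl]-1-[(1R,5S)-2,6,6-trimethyl-5-(3-methylbut-2-en-1-yl)cyclohex-2-en-1-yl]pent-3-en-2-yl benzoate (diastereomer mixture at the two chain stereocentres) | CC(C)=CC[C@H]1CC=C(C)[C@@H](C(C(OC(=O)c2ccccc2)/C(C)=C/CO[Si](C)(C)C(C)(C)C)S(=O)(=O)c2ccc(C)cc2)C1(C)C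
F11 | step 10 | tert-butyldimethyl{[(2E,4E)-3-methyl-5-[(1R,5S)-2,6,6-trimethyl-5-(3-methylbut-2-en-1-yl)cyclohex-2-en-1-yl]penta-2,4-dien-1-yl]oxy}silane | CC(C)=CC[C@H]1CC=C(C)[C@@H](/C=C/C(C)=C/CO[Si](C)(C)C(C)(C)C)C1(C)C
A1 | alternative 1 | tert-butyl{[(2E)-4-[(1R,5S)-5-{[(4-methoxyphenyl)methoxy]methyl}-4,6,6-trimethylcyclohex-3-en-1-yl]-2-methylbut-2-en-1-yl]oxy}dimethylsilane | COc1ccc(cc1)COC[C@H]2C(C)=CC[C@H](C/C=C(\C)CO[Si](C)(C)C(C)(C)C)C2(C)C
A2 | alternative 1 | 1,3-dioxo-2,3-dihydro-1H-isoindol-2-yl 2-[(1R,5S)-5-{[(4-methoxyphenyl)methoxy]methyl}-4,6,6-trimethylcyclohex-3-en-1-yl]acetate | COc1ccc(cc1)COC[C@H]2C(C)=CC[C@H](CC(=O)ON3C(=O)c4ccccc4C3=O)C2(C)C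
A3 | alternative 1 | tert-butyl{[(2E)-3-iodo-2-methylprop-2-en-1-yl]oxy}dimethylsilane | I/C=C(\C)CO[Si](C)(C)C(C)(C)C
A4 | alternative 2 | tert-butyldimethyl{[(2E,4E)-3-methyl-5-[(1R,5S)-2,6,6-trimethyl-5-(3-methylbut-2-en-1-yl)cyclohex-2-en-1-yl]penta-2,4-dien-1-yl]oxy}silane | CC(C)=CC[C@H]1CC=C(C)[C@@H](/C=C/C(C)=C/CO[Si](C)(C)C(C)(C)C)C1(C)C
A5 | alternative 2 | (1S,5S)-2,4,4-trimethyl-5-(3-methylbut-2-en-1-yl)cyclohex-2-en-1-yl pyridine-2-carboxylate | CC(C)=CC[C@H]1C[C@H](OC(=O)c2ccccn2)C(C)=CC1(C)C
A6 | alternative 2 | tert-butyl{[(2E,4E)-5-iodo-3-methylpenta-2,4-dien-1-yl]oxy}dimethylsilane | I/C=C/C(C)=C/CO[Si](C)(C)C(C)(C)C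
A7 | alternative 3 | [(1S,5R)-5-{(2E)-4-[(tert-butyldimethylsilyl)oxy]-3-methylbut-2-en-1-yl}-2,6,6-trimethylcyclohex-2-en-1-yl]methanol | OC[C@H]1C(C)=CC[C@H](C/C=C(\C)CO[Si](C)(C)C(C)(C)C)C1(C)C
A8 | alternative 3 | tributyl({[(1S,5S)-5-{(2E)-4-[(tert-butyldimethylsilyl)oxy]-3-methylbut-2-en-1-yl}-2,4,4-trimethylcyclohex-2-en-1-yl]oxy}methyl)stannane | CC(C)(C)[Si](C)(C)OC/C(C)=C/C[C@H]1C[C@H](OC[Sn](CCCC)(CCCC)CCCC)C(C)=CC1(C)C
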